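**Assumption:** the target SMILES has no stereocentre and no stereogenic double bond (the prenyl alkene carries two identical methyls), so the molecule is achiral and no stereocontrol is needed.

## Retrosynthetic overview

1. Target 16 ⇐ tris‑MOM ether 15 by one global acetal cleavage.
2. 15 ⇐ Ullmann C–O coupling of ring‑A aryl bromide 6 (19 heavy atoms) with ring‑B phenol 14 (20 heavy atoms).
3. 6 ⇐ 3‑bromophenol: lithiation between Br and OMOM with a chloroformate quench, then Ir C–H borylation/oxidation for the 4‑oxygen.
4. 14 ⇐ hydroquinone: dimethyl ether, 2,5‑dibromide, one Br to prenyl, the other Br to OH then OMOM, and a final directed ortho‑metalation/oxidation.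
5. No ring is constructed; both benzene rings come from commercial aromatics.

## Ring A branch

**Step 1**
Reactants: 1, 3‑bromophenol
Product: 2, 1‑bromo‑3‑(methoxymethoxy)benzene
Conditions: MOMCl, i‑Pr2NEt, CH2Cl2, 0 °C → rt
Reagents that add atoms: chloromethyl methyl ether, COCCl
Why: Phenol O‑alkylation (Williamson‑type acetal formation); the MOM group later directs the metalation and is removed by mild acid at the end.

**Step 2**
Reactants: 2, 1‑bromo‑3‑(methoxymethoxy)benzene; 3, methyl chloroformate
Product: 4, methyl 2‑bromo‑6‑(methoxymethoxy)benzoate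
Conditions: LDA, THF, −78 °C, 1 h; cannulate into ClCO2Me (3 equiv), THF, −78 °C
Reagents that add atoms: methyl chloroformate (3), COC(=O)Cl
Why: Directed ortho‑metalation at the C–H flanked by Br and OMOM (the most acidic site); LDA avoids Br/Li exchange, −78 °C suppresses aryne formation, and inverse addition to the chloroformate limits ketone formation.

**Step 3**
Reactants: 4, methyl 2‑bromo‑6‑(methoxymethoxy)benzoate
Product: 5, methyl 2‑bromo‑4‑hydroxy‑6‑(methoxymethoxy)benzoate
Conditions: [Ir(OMe)(cod)]2 (1.5 mol%), dtbpy (3 mol%), B2pin2, THF, 80 °C; then 30% H2O2, aq NaOH, THF, 0 °C (one pot)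
Reagents that add atoms: hydrogen peroxide, OO (supplies the phenolic O; the Bpin group is not retained)
Why: Sterically controlled Ir‑catalysed C–H borylation followed by boronate oxidation; C4 is the only C–H with no ortho substituent, and the aryl bromide, the MOM ether and the hindered ester all tolerate the conditions.

**Step 4**
Reactants: 5, methyl 2‑bromo‑4‑hydroxy‑6‑(methoxymethoxy)benzoate
Product: 6, methyl 2‑bromo‑4,6‑bis(methoxymethoxy)benzoate
Conditions: MOMCl, i‑Pr2NEt, CH2Cl2, 0 °C → rt
Reagents that add atoms: chloromethyl methyl ether, COCCl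
Why: Acetal protection of the acidic para‑hydroxybenzoate OH so that it cannot compete as a nucleophile in the Ullmann coupling.

## Ring B branch

**Step 5**
Reactants: 7, hydroquinone
Product: 8, 1,4‑dimethoxybenzene
Conditions: MeI, K2CO3, acetone, reflux
Reagents that add atoms: iodomethane, CI
Why: Double Williamson etherification installs the two para‑related methyl ethers of ring B.

**Step 6**
Reactants: 8, 1,4‑dimethoxybenzene
Product: 9, 1,4‑dibromo‑2,5‑dimethoxybenzene
Conditions: Br2 (2.1 equiv), AcOH, rt
Reagents that add atoms: bromine, BrBr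
Why: Electrophilic aromatic bromination; the second bromine enters para to the first to give the crystalline 2,5‑dibromide.

**Step 7**
Reactants: 9, 1,4‑dibromo‑2,5‑dimethoxybenzene; 10, prenyl bromide
Product: 11, 1‑bromo‑2,5‑dimethoxy‑4‑(3‑methylbut‑2‑en‑1‑yl)benzene
Conditions: n‑BuLi (1.0 equiv), THF, −78 °C; CuBr·SMe2; then 10, −78 → 0 °C
Reagents that add atoms: prenyl bromide (10), CC(C)=CCBr
Why: Mono Br/Li exchange, transmetalation to copper and allylic substitution; attack at the primary carbon (SN2) is favoured because SN2′ would create a quaternary benzylic centre.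

**Step 8**
Reactants: 11, 1‑bromo‑2,5‑dimethoxy‑4‑(3‑methylbut‑2‑en‑1‑yl)benzene
Product: 12, 2,5‑dimethoxy‑4‑(3‑methylbut‑2‑en‑1‑yl)phenol
Conditions: n‑BuLi, THF, −78 °C; B(OMe)3, −78 °C → rt; then 30% H2O2, aq NaOH, 0 °C
Reagents that add atoms: hydrogen peroxide, OO (supplies the phenolic O; boron is not retained)
Why: Br/Li exchange (much faster than benzylic deprotonation at −78 °C), borylation and boronate oxidation; alkaline peroxide does not touch the isolated trisubstituted alkene.

**Step 9**
Reactants: 12, 2,5‑dimethoxy‑4‑(3‑methylbut‑2‑en‑1‑yl)phenol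
Product: 13, 1,4‑dimethoxy‑2‑(methoxymethoxy)‑5‑(3‑methylbut‑2‑en‑1‑yl)benzene
Conditions: MOMCl, i‑Pr2NEt, CH2Cl2, 0 °C → rt
Reagents that add atoms: chloromethyl methyl ether, COCCl
Why: MOM protection of the oxygen that ends up as the free ring‑B OH; it also provides the directing group for the next metalation.

**Step 10**
Reactants: 13, 1,4‑dimethoxy‑2‑(methoxymethoxy)‑5‑(3‑methylbut‑2‑en‑1‑yl)benzene
Product: 14, 3,6‑dimethoxy‑2‑(methoxymethoxy)‑5‑(3‑methylbut‑2‑en‑1‑yl)phenol
Conditions: n‑BuLi, TMEDA, THF, −40 → 0 °C; B(OMe)3, −78 °C → rt; then 30% H2O2, aq NaOH, 0 °C; Na2S2O3 quench, work up under Ar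
Reagents that add atoms: hydrogen peroxide, OO (supplies the phenolic O; boron is not retained)
Why: Directed ortho‑metalation at the C–H flanked by OMOM and OMe (cooperative directing effect, favoured over the C–H next to the prenyl group), then borylation/oxidation to the phenol that will be arylated.

## Coupling and endgame

**Step 11**
Reactants: 6, methyl 2‑bromo‑4,6‑bis(methoxymethoxy)benzoate; 14, 3,6‑dimethoxy‑2‑(methoxymethoxy)‑5‑(3‑methylbut‑2‑en‑1‑yl)phenol
Product: 15, methyl 2‑[3,6‑dimethoxy‑2‑(methoxymethoxy)‑5‑(3‑methylbut‑2‑en‑1‑yl)phenoxy]‑4,6‑bis(methoxymethoxy)benzoate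
Conditions: CuI (20 mol%), picolinic acid (40 mol%), K3PO4, degassed DMSO, 4 Å MS, 90 °C, Ar
Reagents that add atoms: none
Why: Ullmann‑type Cu‑catalysed diaryl ether synthesis; the ortho ester activates the C–Br bond, the picolinic acid system accepts 2,6‑disubstituted phenols, and MOM ethers, the prenyl group and the hindered methyl ester survive anhydrous base.

**Step 12**
Reactants: 15, the tris‑MOM diaryl ether
Product: 16, methyl 2,4‑dihydroxy‑6‑[2‑hydroxy‑3,6‑dimethoxy‑5‑(3‑methylbut‑2‑en‑1‑yl)phenoxy]benzoate
Conditions: 3 M HCl in MeOH, 40 °C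
Reagents that add atoms: none
Why: Acid‑catalysed acetal methanolysis removes all three MOM groups; the prenyl group has no ortho OH (so no chroman formation), the aryl methyl ethers are inert, and MeOH makes any ester exchange degenerate.

## Compound list

1 | 3‑bromophenol | Oc1cccc(Br)c1 | starting material
2 | 1‑bromo‑3‑(methoxymethoxy)benzene | COCOc1cccc(Br)c1 | intermediate
3 | methyl chloroformate | COC(=O)Cl | starting material
4 | methyl 2‑bromo‑6‑(methoxymethoxy)benzoate | COCOc1cccc(Br)c1C(=O)OC | intermediate
5 | methyl 2‑bromo‑4‑hydroxy‑6‑(methoxymethoxy)benzoate | COCOc1cc(O)cc(Br)c1C(=O)OC | intermediate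
6 | methyl 2‑bromo‑4,6‑bis(methoxymethoxy)benzoate | COCOc1cc(OCOC)cc(Br)c1C(=O)OC | intermediate
7 | hydroquinone | Oc1ccc(O)cc1 | starting material
8 | 1,4‑dimethoxybenzene | COc1ccc(OC)cc1 | intermediate
9 | 1,4‑dibromo‑2,5‑dimethoxybenzene | COc1cc(Br)c(OC)cc1Br | intermediate
10 | prenyl bromide (1‑bromo‑3‑methylbut‑2‑ene) | CC(C)=CCBr | starting material
11 | 1‑bromo‑2,5‑dimethoxy‑4‑(3‑methylbut‑2‑en‑1‑yl)benzene | COc1cc(Br)c(OC)cc1CC=C(C)C | intermediate
12 | 2,5‑dimethoxy‑4‑(3‑methylbut‑2‑en‑1‑yl)phenol | COc1cc(O)c(OC)cc1CC=C(C)C | intermediate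
13 | 1,4‑dimethoxy‑2‑(methoxymethoxy)‑5‑(3‑methylbut‑2‑en‑1‑yl)benzene | COCOc1cc(OC)c(CC=C(C)C)cc1OC | intermediate
14 | 3,6‑dimethoxy‑2‑(methoxymethoxy)‑5‑(3‑methylbut‑2‑en‑1‑yl)phenol | COCOc1c(O)c(OC)c(CC=C(C)C)cc1OC | intermediate
15 | methyl 2‑[3,6‑dimethoxy‑2‑(methoxymethoxy)‑5‑(3‑methylbut‑2‑en‑1‑yl)phenoxy]‑4,6‑bis(methoxymethoxy)benzoate | COC(=O)c1c(OCOC)cc(OCOC)cc1Oc1c(OCOC)c(OC)cc(CC=C(C)C)c1OC | intermediate
16 | methyl 2,4‑dihydroxy‑6‑[2‑hydroxy‑3,6‑dimethoxy‑5‑(3‑methylbut‑2‑en‑1‑yl)phenoxy]benzoate | COC(=O)c1c(O)cc(O)cc1Oc1c(O)c(OC)cc(CC=C(C)C)c1OC | target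

## Step count

- Total steps: 12 (ring A branch 4, ring B branch 6, coupling 1, deprotection 1).
- Longest linear sequence: 8 (steps 5–12, hydroquinone to target), i.e. 8 of 12.

## Steps most likely to fail, with fallbacks

1. **Step 11 (Ullmann coupling).** The phenol is 2,6‑dioxygenated, hindered and easily oxidised. Fallback: change the electrophile class. Convert 6 to the iodide (aromatic Finkelstein), make the aryl(2,4,6‑trimethoxyphenyl)iodonium salt, and O‑arylate the potassium salt of 14 without metal at room temperature. Ring A would carry allyl ethers instead of MOM if the acidic salt formation cleaves the acetals.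

2. **Step 10 (metalation with the prenyl group present).** Benzylic/allylic deprotonation may compete, and the tetra‑oxygenated phenol is air‑sensitive. Fallback: install the oxygen before the prenyl group.
   - Lithiate/oxidise 8 to 2,5‑dimethoxyphenol, MOM‑protect, then lithiate/oxidise again to 3,6‑dimethoxy‑2‑(methoxymethoxy)phenol.
   - Mask the new OH as a pivalate so that NBS brominates para to the OMOM oxygen.
   - Introduce prenyl by Pd‑catalysed Stille coupling with tributyl(prenyl)stannane, then cleave the pivalate to reach 14.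

3. **Step 2 (lithiation ortho to bromine with a chloroformate quench).** Aryne formation, halogen migration or over‑addition to the ester are possible. Fallback: introduce the carbon electrophilically. Carry out the Ir borylation/oxidation on 2 and remove the MOM group to give 5‑bromoresorcinol. Vilsmeier–Haack formylation then goes ortho to Br and para to OH. Bis‑MOM protection, Pinnick oxidation and MeI/K2CO3 esterification give 6.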